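**Retrosynthetic overview**
1. Target ⇐ reductive radical cascade of a 3-chloro type A bicyclo[3.3.1]nonane-2,4,9-trione: the C3 radical closes C3–C29 (7-exo, homoadamantane), then C30–C2″ (5-exo, cyclopentane), and hydrogen capture gives the isopropyl group.
2. Bicyclic chloride ⇐ cationic cyclization (C8 cation onto C1) of a monocyclic dearomatized acylphloroglucinol with geranyl + lavandulyl on C5 and Cl + prenyl on C3; the chlorine blocks C3 so only the benzoyl-bearing carbon can close, and later serves as the radical source.
3. Monocycle ⇐ three successive C-alkylations of 3-chloro-2,4,6-trihydroxybenzophenone: (S)-lavandulyl at the free arene carbon, geranyl (dearomatizing, sets C5), prenyl (at the C–Cl carbon).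
4. (S)-Lavandulol ⇐ Evans deconjugative alkylation of an N-(3-methylbut-2-enoyl)oxazolidinone with prenyl bromide.
5. Ring order: ring B of the bicyclo[3.3.1]nonane (C1–C8) → seven-membered homoadamantane bridge (C3–C29) → cyclopentane (C30–C2″).

Assumption: locants are C1 = benzoyl-bearing ring carbon, C2/C4/C9 = ring carbonyl carbons, C3 = carbon between C2 and C4, C5 = geranyl-bearing carbon, C6–C7–C8 = lavandulyl CH2, CH and isopropenyl carbon, C28–C30 = prenyl arm on C7, C1″–C3″ = prenyl on C3; enolizable compounds are drawn as one tautomer, and 13 and 14 are used as C3-epimer mixtures (C3 becomes a planar radical in step 9).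

**Step 1**
Reactants: 1 (S)-4-benzyl-1,3-oxazolidin-2-one; 2 3-methylbut-2-enoyl chloride
Product: 3 (S)-4-benzyl-3-(3-methylbut-2-enoyl)-1,3-oxazolidin-2-one
Conditions: n-BuLi, THF, −78 °C; then 2, −78 → 0 °C
Reagents that add atoms: none
Why: N-acylation of the lithiated Evans oxazolidinone (nucleophilic acyl substitution); no new stereocentre.

**Step 2**
Reactants: 3 (S)-4-benzyl-3-(3-methylbut-2-enoyl)-1,3-oxazolidin-2-one; 4 prenyl bromide (1-bromo-3-methylbut-2-ene)
Product: 5 (4S)-4-benzyl-3-[(2S)-5-methyl-2-(prop-1-en-2-yl)hex-4-enoyl]-1,3-oxazolidin-2-one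
Conditions: NaN(SiMe3)2, THF, −78 °C; then 4, −78 → −40 °C
Reagents that add atoms: none
Why: Evans asymmetric alkylation in its deconjugative form: γ-deprotonation gives the chelated Z-dienolate, which is alkylated at the α-carbon on the face opposite the benzyl group, setting the (2S) centre.

**Step 3**
Reactants: 5 (4S)-4-benzyl-3-[(2S)-5-methyl-2-(prop-1-en-2-yl)hex-4-enoyl]-1,3-oxazolidin-2-one
Product: 6 (S)-lavandulol [(2S)-5-methyl-2-(prop-1-en-2-yl)hex-4-en-1-ol]
Conditions: LiBH4, H2O (1 equiv), Et2O, 0 °C
Reagents that add atoms: none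
Why: hydride reduction of the imide carbonyl releases the primary alcohol and the recoverable auxiliary without epimerizing the adjacent stereocentre.

**Step 4**
Reactants: 7 2,4,6-trihydroxybenzophenone
Product: 8 3-chloro-2,4,6-trihydroxybenzophenone
Conditions: N-chlorosuccinimide (1.0 equiv), MeCN, −20 → 0 °C
Reagents that add atoms: N-chlorosuccinimide, O=C1CCC(=O)N1Cl
Why: electrophilic aromatic chlorination at one of the two equivalent free ring carbons; the chlorine marks the future C3, steers the later alkylations and becomes the radical source.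

**Step 5**
Reactants: 8 3-chloro-2,4,6-trihydroxybenzophenone; 6 (S)-lavandulol
Product: 10 3-chloro-5-[(2R)-5-methyl-2-(prop-1-en-2-yl)hex-4-en-1-yl]-2,4,6-trihydroxybenzophenone (the (S)-lavandulyl arene; R only through the CIP priority change), via (S)-lavandulyl triflate 9 (not isolated)
Conditions: 6, Tf2O, 2,6-lutidine, CH2Cl2, −78 °C; then cannulated into 8, LiN(SiMe3)2 (4 equiv), THF–toluene, −78 → 0 °C; aq. HCl
Reagents that add atoms: none
Why: triflation followed by SN2 C-alkylation of the lithium phloroglucinolate at its only unsubstituted ring carbon (tight lithium–oxygen pairing in a weakly polar medium disfavours O-alkylation); the lavandulyl stereocentre is not touched.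

**Step 6**
Reactants: 10 3-chloro-5-[(S)-lavandulyl]-2,4,6-trihydroxybenzophenone; 11 geranyl bromide [(2E)-1-bromo-3,7-dimethylocta-2,6-diene]
Product: 12 2-benzoyl-4-chloro-6-geranyl-3,5-dihydroxy-6-[(S)-lavandulyl]cyclohexa-2,4-dien-1-one (ring C6 = C5; configuration as in the SMILES)
Conditions: 11 (1.05 equiv), N-(9-anthracenylmethyl)cinchonidinium bromide (10 mol %; the cinchoninium pseudo-enantiomer if that proves to be the matched one), CsOH·H2O, toluene–CH2Cl2, −50 °C
Reagents that add atoms: none
Why: Proposed new method: the phenolate is C-allylated (SN2) at C5, its most nucleophilic ring carbon (the chlorine-bearing C3 is less basic and the acyl-bearing C1 does not alkylate), inside a chiral ammonium–phenolate ion pair that should shield one face of the planar ring and so set the quaternary C5 centre relative to the fixed lavandulyl centre; closest known reaction type: phase-transfer-catalysed enantioselective alkylative dearomatization of acylphloroglucinols; any C5 epimer formed is carried on and removed after step 8, where it gives the separable C7-exo bicycle.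

**Step 7**
Reactants: 12 dearomatized chloro-enol (C5 geranyl/lavandulyl); 4 prenyl bromide
Product: 13 1-benzoyl-3-chloro-5-geranyl-5-[(S)-lavandulyl]-3-prenylcyclohexane-2,4,9-trione as its C9 enol (C3 epimers)
Conditions: LiN(SiMe3)2 (2.1 equiv), THF–toluene, −78 °C; then 4, −78 → 0 °C; aq. HCl
Reagents that add atoms: none
Why: SN2 C-alkylation of the α-chloro-β-diketone enolate at C3, the only enolizable ring carbon left besides the acyl-bearing C1; the new C3 centre forms unselectively and is erased in step 9.

**Step 8**
Reactants: 13 C3-chloro-C3-prenyl monocycle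
Product: 14 1-benzoyl-3-chloro-5-geranyl-8,8-dimethyl-3,7-diprenylbicyclo[3.3.1]nonane-2,4,9-trione (C7 prenyl endo, i.e. syn to the C2–C3–C4 bridge; absolute configuration as in the SMILES; C3 epimers)
Conditions: HCO2H, 23 °C
Reagents that add atoms: none
Why: Proposed new method: Markovnikov protonation of the isopropenyl group gives the tertiary C8 cation, which can be captured at carbon only by C1 because C3 is blocked as a quaternary C(Cl)(prenyl) centre (O-capture gives a tertiary enol ether that re-ionizes in the acid), closing ring B between two quaternary carbons; the C1 configuration follows from C5 and the pre-set lavandulyl centre becomes the endo C7 centre; closest known reaction type: formic-acid-mediated biomimetic cationic cyclization of dearomatized lavandulyl acylphloroglucinols, which closes onto the alkyl-bearing enol carbon when that carbon is free.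

**Step 9**
Reactants: 14 type A bicyclic chloride
Product: 15 CNP0155129.1 (target; homoadamantane cage with the C3–C29-fused cyclopentane on the C1/C2 flank and the isopropyl group on its convex face)
Conditions: (Me3Si)3SiH (1.3 equiv, syringe pump), AIBN (20 mol %), PhH (0.005 M), 80 °C
Reagents that add atoms: none
Why: radical dehalogenation-initiated cascade: the silyl radical abstracts chlorine to give the planar electrophilic C3 (1,3-diketone) radical, which adds 7-exo-trig to C29 of the endo C7 prenyl group held under it (the C28–C29 bond tilts toward C6H2 and away from the C8 gem-dimethyl group, turning C30 to the C1/C2 flank and setting C29), the tertiary C30 radical closes 5-exo-trig onto C2″ with the CMe2 terminus on the convex face (setting C2″), and the last tertiary radical takes hydrogen from the silane to give the isopropyl group; both C3 epimers of 14 converge.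

**Compound list**
1 | (S)-4-benzyl-1,3-oxazolidin-2-one | O=C1N[C@@H](Cc2ccccc2)CO1 | starting material
2 | 3-methylbut-2-enoyl chloride | CC(C)=CC(Cl)=O | starting material
3 | (S)-4-benzyl-3-(3-methylbut-2-enoyl)-1,3-oxazolidin-2-one | CC(C)=CC(=O)N1[C@@H](Cc2ccccc2)COC1=O | intermediate
4 | prenyl bromide | CC(C)=CCBr | starting material
5 | (4S)-4-benzyl-3-[(2S)-5-methyl-2-(prop-1-en-2-yl)hex-4-enoyl]-1,3-oxazolidin-2-one | CC(C)=CC[C@@H](C(C)=C)C(=O)N1[C@@H](Cc2ccccc2)COC1=O | intermediate
6 | (S)-lavandulol | CC(C)=CC[C@@H](C(C)=C)CO | intermediate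
7 | 2,4,6-trihydroxybenzophenone | O=C(c1ccccc1)c1c(O)cc(O)cc1O | starting material
8 | 3-chloro-2,4,6-trihydroxybenzophenone | O=C(c1ccccc1)c1c(O)cc(O)c(Cl)c1O | intermediate
9 | (S)-lavandulyl triflate | CC(C)=CC[C@@H](C(C)=C)COS(=O)(=O)C(F)(F)F | intermediate (not isolated)
10 | 3-chloro-5-[(S)-lavandulyl]-2,4,6-trihydroxybenzophenone | CC(C)=CC[C@H](Cc1c(O)c(Cl)c(O)c(C(=O)c2ccccc2)c1O)C(C)=C | intermediate
11 | geranyl bromide | CC(C)=CCC/C(C)=C/CBr | starting material
12 | 2-benzoyl-4-chloro-6-geranyl-3,5-dihydroxy-6-[(S)-lavandulyl]cyclohexa-2,4-dien-1-one | CC(C)=CCC/C(C)=C/C[C@@]1(C[C@@H](CC=C(C)C)C(C)=C)C(O)=C(Cl)C(O)=C(C(=O)c2ccccc2)C1=O | intermediate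
13 | 1-benzoyl-3-chloro-5-geranyl-5-[(S)-lavandulyl]-3-prenylcyclohexane-2,4,9-trione, C9 enol, C3 epimers | CC(C)=CCC/C(C)=C/C[C@@]1(C[C@@H](CC=C(C)C)C(C)=C)C(=O)C(Cl)(CC=C(C)C)C(=O)C(C(=O)c2ccccc2)=C1O | intermediate
14 | 1-benzoyl-3-chloro-5-geranyl-8,8-dimethyl-3,7-diprenylbicyclo[3.3.1]nonane-2,4,9-trione, C7 prenyl endo, C3 epimers | CC(C)=CCC/C(C)=C/C[C@@]12C[C@@H](CC=C(C)C)C(C)(C)[C@@](C(=O)c3ccccc3)(C(=O)C(Cl)(CC=C(C)C)C1=O)C2=O | intermediate
15 | CNP0155129.1 | CC(C)=CCC/C(C)=C/C[C@@]12C[C@H]3C[C@@H]4C(C)(C)[C@@H](C(C)C)C[C@]4(C1=O)C(=O)[C@@](C(=O)c1ccccc1)(C2=O)C3(C)C | target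

**Totals and risks**
Total step count: 9. Longest linear sequence: 8 (steps 1, 2, 3, 5, 6, 7, 8, 9); the benzophenone branch is 6 steps.

The three steps most likely to fail:

Step 8 (cationic closure onto the acyl-bearing C1). The risks are protonation of the geranyl or prenyl alkenes, persistent O-closure, and loss of the C7 centre through a C7=C8 alkene, which would leak to the exo bicycle. The fallback sets out from 13 and returns at 14. Only the 1,1-disubstituted isopropenyl alkene is activated, by hydrogen-atom transfer with Co(salen) [Co(C16H14N2O2)], N-fluoro-2,4,6-trimethylpyridinium tetrafluoroborate and PhSiH3. Radical–polar crossover at C8 is expected to give the O-closed 2,2-dimethyl-3-prenyl dihydropyran isomer F2 (C9–O–C8). F2 is then ionized under aprotic conditions (Me3SiOTf, 2,6-di-tert-butyl-4-methylpyridine, CH2Cl2, −78 → −20 °C), where no proton is available for the trisubstituted alkenes, and the C8 cation–silyl enol ether pair collapses at C1 to give 14.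

Step 5 (C- versus O-alkylation of the arene with a β-branched primary triflate). The fallback sets out from 8 and returns at 12, bypassing 10. Compound 8 is first C-geranylated at its free ring carbon (11, 10 % aq. KOH, 0 °C) to give 3-chloro-5-geranyl-2,4,6-trihydroxybenzophenone F1. F1 is then dearomatized with triflate 9 [LiN(SiMe3)2, THF–toluene, −78 → 0 °C], so that the sluggish electrophile is used for C-alkylation of a fully substituted lithium acylphloroglucinolate. This order has no catalyst control at C5, so 12 is obtained with its C5 epimer, which is removed after step 8.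

Step 9 (premature reduction of the C3 radical, or incomplete second closure). The fallback sets out from 14 and returns at 15. Zn dust in AcOH removes the chlorine to give the enolized 1-benzoyl-5-geranyl-8,8-dimethyl-3,7-diprenylbicyclo[3.3.1]nonane-2,4,9-trione F3; this is also the by-product of premature reduction in step 9, so that material is recycled. F3 is then cycloisomerized without net redox change: [Ir{dF(CF3)ppy}2(dtbbpy)]PF6 (2 mol %), 2,4,6-triisopropylbenzenethiol (10 mol %), 2,4,6-collidine, MeCN, blue LEDs. The photo-excited catalyst oxidizes the enolate to the same C3 radical, the 7-exo/5-exo cascade follows, and the thiol delivers the final hydrogen atom, giving 15.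

**Further compounds**
F1 | step 5 | 3-chloro-5-geranyl-2,4,6-trihydroxybenzophenone | CC(C)=CCC/C(C)=C/Cc1c(O)c(Cl)c(O)c(C(=O)c2ccccc2)c1O
F2 | step 8 | O-cyclized dihydropyran isomer of 13 (C9–O–C8 bond; C3 epimers) | CC(C)=CCC/C(C)=C/C[C@]12C[C@@H](CC=C(C)C)C(C)(C)OC1=C(C(=O)c3ccccc3)C(=O)C(Cl)(CC=C(C)C)C2=O
F3 | step 9 | 1-benzoyl-5-geranyl-8,8-dimethyl-3,7-diprenylbicyclo[3.3.1]nonane-2,4,9-trione, C2 enol, C7 prenyl endo | CC(C)=CCC/C(C)=C/C[C@@]12C[C@@H](CC=C(C)C)C(C)(C)[C@@](C(=O)c3ccccc3)(C(O)=C(CC=C(C)C)C1=O)C2=O
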